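The runs are simulated for substances that don't exist.

Ask what stands in the flask at 4.0 min, given these charges and readings.

- at 4.0 min, what has stopped the reaction, if anything has (all of the substrate has reacted / it is still moving / the partner has run out first / the reagent has run out first)
- part of the substrate gone at 4.0 min
- the target standing at 4.0 min, as a percentage of the substrate charged

| setting | theta | beta | flask |
|---|---|---|---|
| substrate | 1.6 M | 1.6 M | 1.6 M |
| partner | 1 equiv | 0.50 equiv | 1.00 equiv |
| reagent | 0.55 equiv | 1.1 equiv | 1.10 equiv |
| remark | run made earlier | run made earlier |  |
| time |  |  | 4.0 min |

- theta (time / min: substrate / %, target / %): 0.833: 54.7, 19.2; 1.50: 53.6, 23.7; 2.50: 54.7, 22.2; 3.00: 54.7, 22.0; 4.00: 54.8, 20.2; 5.00: 55.2, 20.9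
- beta (time / min: substrate / %, target / %): 0.417: 30.3, 24.7; 1.33: 22.9, 41.0; 2.00: 24.5, 43.4; 3.00: 24.0, 41.9; 5.00: 24.3, 43.4

(readings scatter by 1 percentage point)

- what was read earlier has a scatter of 1 percentage point, one standard deviation
- a reading or a percentage of target counts all its forms, free or not
- the reaction counts as stopped when no species that holds the substrate changes by six tenths of a point or more over the second half of the time
- what has gone from substrate into another species counts as reacted, even if it can come back

Begin with the theta run, flat within the scatter from 1.50 min on: its readings from there average 54.6 % substrate and 21.8 % target, leaving 23.6 % of the charge unread. Suppose this unread form trades reversibly with substrate; at standstill the forward and back rates are equal, time drops out of their quotient, and the hold ratio, unread share over substrate, 0.432, acts as an equilibrium constant. Next divide theta's reagent by its target, a cost of 2.52 equivalents per unit of target. The flask has theta's partner and twice its reagent, so wager on reagent as the limiting reagent, with target 43.6 %. Split the remainder by the hold ratio: substrate 39.4 %, conversion 60.6 %.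

The weak link is the hold ratio, since beta, averaged from 1.33 min on, reads 23.9 % substrate and 42.4 % target, which gives 1.41, more than theta's. Reforge it: beta's target stands beside a partner charge of 0.50 equiv, so suppose that a second unread form, 23.4 % of the charge, waits there for partner, and reckon none in the flask, which has twice beta's partner.

The forecast said the reagent has run out first, with conversion 84 % (76 % to 92 %) and target 49 % (42 % to 60 %), judging that “the flask is not partner-limited”; its conversion stands above mine. The flask gives this answer: the reagent has run out first, with 0 % of the reagent left, conversion 62.0 % and target 45.6 %.

    substrate + reagent → open intermediate (k = 0.0560 /M/s)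
    crystals ⇌ target, rate k2*(cs2 - [target]) while solid is left; crystals form when [target] > cs2 (solubility = 1.20 M, k = 0.910 /s)
    open intermediate + second intermediate → target (k = 0.140 /M/s)
    substrate ⇌ dormant form (K = 0.430, k = 0.0390 /s)
    reagent + partner → second intermediate (k = 0.0780 /M/s)

The unread form is the dormant form, whose relaxation half-life with substrate, 0.0891 min, is short against both 4.0 min and the 0.638 min at which reagent falls under a fiftieth of its charge, and in the flask at 4.00 min the hold ratio 0.432 times substrate 38.0 % gives 16.4 % against a dormant form of 16.3 %. The neighbouring flask with 0.400 equiv of partner holds 36.7 % open intermediate and 18.7 % substrate, where the ratio gives 8.08 % and the dormant form stands at 8.04 %.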